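**Retrosynthetic overview**

- Target ⇐ hydrogenolysis of the 2'-O-benzyl ether of the (3S)-isoflavan.
- (3S)-Isoflavan ⇐ enantioselective Ir-catalysed hydrogenation of the C2=C3 enol ether of an achiral 3-aryl-4H-chromene (sets C3).
- 4H-Chromene ⇐ coenzyme Q0 + a ring-B β-methoxystyrene: quinone → o-quinone methide tautomer, oxa-[4+2] (forms O1–C2 and C3–C4, ring A re-aromatises), then loss of MeOH.
- Coenzyme Q0 ⇐ oxidative de-aromatisation of 3,4,5-trimethoxytoluene (the two new oxygens become O1 and 6-OH, the methyl becomes C4); enol ether ⇐ 2-hydroxy-3,4-dimethoxybenzaldehyde (benzylation, Wittig).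
- Ring order: rings A and B come from the two arenes; the pyran ring is formed last, in the cycloaddition.

Assumption: the ligand antipode in step 5 is the one that gives (3S); the sense is assigned from the quadrant model for Ir–P,N catalysts and is to be confirmed by chiral HPLC on the first run (both antipodes are available).

**Route**

Step 1
Reactants: 1 3,4,5-trimethoxytoluene
Product: 3 2,3-dimethoxy-5-methyl-1,4-benzoquinone (coenzyme Q0), via 2,3,4-trimethoxy-6-methylphenol 2 (not isolated)
Conditions: 30% aq. H2O2, HCO2H, 40 °C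
Reagents that add atoms: hydrogen peroxide, OO
Why: Oxidative de-aromatisation of an electron-rich arene to a p-quinone: performic acid hydroxylates the only free ring position (ortho to CH3, para to OMe) and the resulting p-methoxyphenol is oxidised on with loss of methanol, a known conversion of this bulk arene that lies off the longest linear sequence.

Step 2
Reactants: 4 2-hydroxy-3,4-dimethoxybenzaldehyde
Product: 5 2-(benzyloxy)-3,4-dimethoxybenzaldehyde
Conditions: BnBr, K2CO3, DMF, 60 °C
Reagents that add atoms: benzyl bromide, BrCc1ccccc1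
Why: Williamson ether synthesis; the benzyl group masks the 2'-OH, which would otherwise trap the oxocarbenium/enol ether at C2 as a five-membered acetal in steps 4 and 5.

Step 3
Reactants: 5 2-(benzyloxy)-3,4-dimethoxybenzaldehyde
Product: 6 2-(benzyloxy)-3,4-dimethoxy-1-(2-methoxyethenyl)benzene (E/Z mixture)
Conditions: Ph3P(CH2OMe)Cl, KOtBu, THF, 0 °C to rt
Reagents that add atoms: (methoxymethyl)triphenylphosphonium chloride, COC[P+](c1ccccc1)(c1ccccc1)c1ccccc1.[Cl-]
Why: Wittig methoxymethylenation adds the C2 carbon as an enol ether; the E/Z ratio does not matter because both alkene-derived stereocentres are erased in step 4.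

Step 4
Reactants: 3 2,3-dimethoxy-5-methyl-1,4-benzoquinone, 6 2-(benzyloxy)-3,4-dimethoxy-1-(2-methoxyethenyl)benzene
Product: 9 3-[2-(benzyloxy)-3,4-dimethoxyphenyl]-7,8-dimethoxy-4H-chromen-6-ol, via o-quinone methide 7 (not isolated), via 2-methoxychroman acetal 8 (not isolated)
Conditions: 6 (1.3 equiv), Et3N (0.3 equiv), MeCN, 60 °C, slow addition of 3; then evaporate, CSA (5 mol%), PhMe, 110 °C, 5 Å MS
Reagents that add atoms: none
Why: Proposed new method: amine-catalysed vinylogous enolisation of the quinone methyl gives the o-quinone methide tautomer 7, which the enol ether traps in an inverse-electron-demand oxa-Diels–Alder reaction (nucleophilic aryl-bearing carbon to the methide CH2, quinone oxygen to the acetal carbon, ring A re-aromatising to the free 6-OH phenol), and acid then expels MeOH from acetal 8 (E1) to give planar, achiral 9; the closest known reactions are base-induced quinone → o-quinone methide tautomerisation with trapping (coumarins from duroquinone and malonate, chromenols from prenylquinones) and o-quinone methide/enol ether [4+2] cycloadditions to 2-alkoxychromans.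

Step 5
Reactants: 9 3-[2-(benzyloxy)-3,4-dimethoxyphenyl]-7,8-dimethoxy-4H-chromen-6-ol
Product: 10 (3S)-3-[2-(benzyloxy)-3,4-dimethoxyphenyl]-7,8-dimethoxy-3,4-dihydro-2H-chromen-6-ol
Conditions: H2 (50 bar), [Ir(cod)(tBu-PHOX)]BArF (1 mol%), CH2Cl2, 25 °C
Reagents that add atoms: none
Why: Ir–P,N-catalysed asymmetric hydrogenation of an unfunctionalised trisubstituted cyclic enol ether (the reaction type used for 4H- and 2H-chromenes): H2 adds to one enantioface of C2=C3 under ligand control, which creates C3 as (S), while the benzyl ether and arenes are untouched.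

Step 6
Reactants: 10 (3S)-3-[2-(benzyloxy)-3,4-dimethoxyphenyl]-7,8-dimethoxy-3,4-dihydro-2H-chromen-6-ol
Product: 11 (3S)-3-(2-hydroxy-3,4-dimethoxyphenyl)-7,8-dimethoxy-3,4-dihydro-2H-chromen-6-ol
Conditions: H2 (1 atm), 10% Pd/C, EtOAc–MeOH, 25 °C
Reagents that add atoms: none
Why: Catalytic hydrogenolysis of the aryl benzyl ether under neutral conditions frees the 2'-OH without touching the C3 stereocentre or the chroman C–O bonds.

**Compound list**

1 | 3,4,5-trimethoxytoluene | Cc1cc(OC)c(OC)c(OC)c1 | starting material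
2 | 2,3,4-trimethoxy-6-methylphenol | Cc1cc(OC)c(OC)c(OC)c1O | intermediate (not isolated)
3 | 2,3-dimethoxy-5-methyl-1,4-benzoquinone (coenzyme Q0) | CC1=CC(=O)C(OC)=C(OC)C1=O | intermediate
4 | 2-hydroxy-3,4-dimethoxybenzaldehyde | O=Cc1ccc(OC)c(OC)c1O | starting material
5 | 2-(benzyloxy)-3,4-dimethoxybenzaldehyde | O=Cc1ccc(OC)c(OC)c1OCc1ccccc1 | intermediate
6 | 2-(benzyloxy)-3,4-dimethoxy-1-(2-methoxyethenyl)benzene (E/Z mixture) | COC=Cc1ccc(OC)c(OC)c1OCc1ccccc1 | intermediate
7 | 4-hydroxy-2,3-dimethoxy-6-methylidenecyclohexa-2,4-dien-1-one (o-quinone methide tautomer of 3) | C=C1C=C(O)C(OC)=C(OC)C1=O | intermediate (not isolated)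
8 | 3-[2-(benzyloxy)-3,4-dimethoxyphenyl]-2,7,8-trimethoxy-3,4-dihydro-2H-chromen-6-ol (racemic, cis/trans mixture) | COC1Oc2c(OC)c(OC)c(O)cc2CC1c1ccc(OC)c(OC)c1OCc1ccccc1 | intermediate (not isolated)
9 | 3-[2-(benzyloxy)-3,4-dimethoxyphenyl]-7,8-dimethoxy-4H-chromen-6-ol (achiral) | COc1ccc(C2=COc3c(OC)c(OC)c(O)cc3C2)c(OCc2ccccc2)c1OC | intermediate
10 | (3S)-3-[2-(benzyloxy)-3,4-dimethoxyphenyl]-7,8-dimethoxy-3,4-dihydro-2H-chromen-6-ol | COc1ccc([C@H]2COc3c(cc(O)c(OC)c3OC)C2)c(OCc2ccccc2)c1OC | intermediate
11 | (3S)-3-(2-hydroxy-3,4-dimethoxyphenyl)-7,8-dimethoxy-3,4-dihydro-2H-chromen-6-ol | COc1ccc([C@H]2COc3c(cc(O)c(OC)c3OC)C2)c(O)c1OC | target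

**Step count**

Total steps: 6. Longest linear sequence: 5 (4 → 5 → 6 → 9 → 10 → 11).

**Steps most likely to fail, with fallbacks**

Step 4 is the most likely to fail: the methyl quinone may tautomerise slowly, and the quinone may react in other ways. The fallback sets out from 6 and comes back at 8; it makes the o-quinone methide from an aromatic hydroquinone instead of from the quinone methyl, so that C4 comes from formaldehyde. Commercial 2,3-dimethoxy-1,4-benzoquinone is reduced (Na2S2O4) to 2,3-dimethoxybenzene-1,4-diol F3. F3 is condensed with paraformaldehyde and PhB(OH)2 (cat. EtCO2H, PhMe, Dean–Stark) to the benzodioxaborin 7,8-dimethoxy-2-phenyl-4H-1,3,2-benzodioxaborinin-6-ol F4. Heating F4 with 6 (xylene, 140 °C) releases o-quinone methide 7, which is trapped as acetal 8; the CSA elimination of step 4 then gives 9.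

Step 5 may fail because the enol ether is acid-labile under Ir–H conditions and the ortho-substituted aryl may lower the ee. The fallback sets out from 9 and comes back at 10. Hydration of 9 (aq. HCl, THF) gives the lactol 3-[2-(benzyloxy)-3,4-dimethoxyphenyl]-7,8-dimethoxy-3,4-dihydro-2H-chromene-2,6-diol F5. Its ring-opened α-aryl aldehyde racemises under base, so Ru(diphosphine)(diamine)/KOtBu-catalysed hydrogenation under dynamic kinetic resolution (iPrOH, H2) gives (2S)-2-[2-(benzyloxy)-3,4-dimethoxyphenyl]-3-(2,5-dihydroxy-3,4-dimethoxyphenyl)propan-1-ol F6. Mitsunobu ring closure (PPh3, DIAD, THF) then forms the O1–C2 bond and gives 10.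

Step 1 may give a moderate yield through over-oxidation. The fallback sets out from 1 and comes back at 2, which is isolated this time. Vilsmeier–Haack formylation (POCl3, DMF) gives 2,3,4-trimethoxy-6-methylbenzaldehyde F1. Baeyer–Villiger oxidation (mCPBA, CH2Cl2) gives 2,3,4-trimethoxy-6-methylphenyl formate F2, and hydrolysis (aq. NaOH) gives phenol 2. Phenol 2 is then oxidised to 3 under the step 1 conditions or with CAN in aq. MeCN.

**Further compounds**

F1 | step 1 | 2,3,4-trimethoxy-6-methylbenzaldehyde | Cc1cc(OC)c(OC)c(OC)c1C=O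
F2 | step 1 | 2,3,4-trimethoxy-6-methylphenyl formate | Cc1cc(OC)c(OC)c(OC)c1OC=O
F3 | step 4 | 2,3-dimethoxybenzene-1,4-diol | COc1c(O)ccc(O)c1OC
F4 | step 4 | 7,8-dimethoxy-2-phenyl-4H-1,3,2-benzodioxaborinin-6-ol | COc1c(O)cc2COB(c3ccccc3)Oc2c1OC
F5 | step 5 | 3-[2-(benzyloxy)-3,4-dimethoxyphenyl]-7,8-dimethoxy-3,4-dihydro-2H-chromene-2,6-diol (racemic) | COc1ccc(C2Cc3cc(O)c(OC)c(OC)c3OC2O)c(OCc2ccccc2)c1OC
F6 | step 5 | (2S)-2-[2-(benzyloxy)-3,4-dimethoxyphenyl]-3-(2,5-dihydroxy-3,4-dimethoxyphenyl)propan-1-ol | OC[C@@H](Cc1cc(O)c(OC)c(OC)c1O)c1ccc(OC)c(OC)c1OCc1ccccc1
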